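Cupressuflavone is cut at both rings A instead of at the biaryl bond. The C8–C8'' axis, whose two carbons each sit between the oxygen-bearing C7 and C8a, is taken as the central bond of a 1,4-dioxygenated butadiyne, and the 1,3,5-oxygen pattern of each ring A (O1, O5, O7) as ynol ether plus 3-alkoxyvinylketene. One twofold Danheiser benzannulation of 1,4-bis(triisopropylsiloxy)buta-1,3-diyne with 3-ethoxycyclobutenone therefore builds both rings A around the pre-existing axis and delivers each ring with O1 free, O7 silylated and O5 ethylated. Rings C follow by oxa-Michael addition to an arylpropiolate and cycloacylation at C4a.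

Key step: step 3

Assumption: the target SMILES defines no configuration for the C8–C8'' axis, so the racemic mixture of atropisomers is taken as the target and the axis is not controlled.

Step 1
Reactants: 1 1,4-bis(trimethylsilyl)buta-1,3-diyne; 2 triisopropylsilyl triflate
Product: 5 1,4-bis(triisopropylsiloxy)buta-1,3-diyne, via 1,4-dilithiobuta-1,3-diyne 3 (not isolated), via dilithium buta-1,3-diyne-1,4-diolate 4 (not isolated)
Conditions: MeLi·LiBr (2.1 equiv), THF, −78 °C → rt; LiOOtBu (2.2 equiv, from t-BuOOH and LiN(SiMe3)2), THF, −78 → 0 °C; 2 (2.4 equiv), −78 → 0 °C; pentane, aq. NaHCO3, Et3N-deactivated silica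
Reagents that add atoms: lithium tert-butyl peroxide, [Li+].[O-]OC(C)(C)C
Why: Twofold C–Si cleavage by methyllithium gives the known dilithiodiyne, each lithium acetylide is then oxygenated by the peroxide (electrophilic oxygen transfer to a carbanion, the established route from acetylides to ynolates), and the bulky silyl triflate should silylate the ynolate oxygens and not carbon, as it does with simple ynolates.

Step 2
Reactants: 6 ethoxyacetylene; 7 acetone
Product: 9 3-ethoxycyclobut-2-en-1-one, via ketene 8 (not isolated)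
Conditions: 7, ketene generator (hot filament, ca. 700 °C); ketene stream into 6, CH2Cl2, 0 °C; distillation
Reagents that add atoms: none
Why: Pyrolysis of acetone delivers ketene, which undergoes the known [2+2] cycloaddition with the ynol ether, the nucleophilic CH carbon of 6 bonding to the ketene carbonyl carbon and the ring closing on the enolate carbon to give the 3-ethoxycyclobutenone directly.

Step 3
Reactants: 5 1,4-bis(triisopropylsiloxy)buta-1,3-diyne; 9 3-ethoxycyclobut-2-en-1-one
Product: 12 4,4'-diethoxy-6,6'-bis(triisopropylsiloxy)biphenyl-2,2'-diol, via ethoxyvinylketene 10 (not isolated), via mono-annulated siloxyalkynylphenol 11 (not isolated)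
Conditions: 9 (5 equiv), toluene, 110 °C, slow addition of 5; then K2CO3, MeOH, 0 °C
Reagents that add atoms: none
Why: Proposed new method: heat opens 9 by 4π electrocyclic cleavage to vinylketene 10, whose ketene carbon (future C8a) is attacked by the nucleophilic inner alkyne carbon of 5 (future C8) while C6 closes onto the siloxy-bearing carbon C7 in a polarity-matched [2+2] step, and the 4-vinylcyclobutenone so formed opens (4π) to a dienylketene. Each ring A then closes by 6π electrocyclisation (C4a–C8a) and tautomerises to the phenol, first giving 11 and, after the same sequence on its remaining ynol ether, 12. The closest known reaction is the Danheiser benzannulation of a cyclobutenone with one siloxyalkyne; its twofold use on a conjugated bis(siloxy)diyne, with an alkynyl and then a hindered aryl group on the nucleophilic carbon, is untested. No stereocentre is formed, and the C8–C8'' axis, which is simply the central bond of 5 and is never made by coupling, is obtained racemic. The regiochemistry needed (OH and OSi ortho, OEt para to the axis on both rings) follows from the polarisation of each ynol ether. The chemoselectivity needed is that 11 undergoes the second annulation faster than its new ortho hydroxyl adds to the neighbouring ynol ether; the bulky silyl groups, the acid-free non-polar medium and the slow addition of 5 to an excess of 9 (high stationary ketene concentration) are meant to secure this, and any O-acylated phenol is returned by the final methanolysis.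

Step 4
Reactants: 13 3-(4-methoxyphenyl)propiolic acid
Product: 14 allyl 3-(4-methoxyphenyl)prop-2-ynoate
Conditions: allyl bromide, K2CO3, DMF, rt
Reagents that add atoms: allyl bromide, C=CCBr
Why: Carboxylate O-alkylation (SN2) at room temperature, below the threshold for decarboxylation of the arylpropiolate; the allyl ester is chosen because it can later be removed under neutral conditions that spare aryl silyl ethers and the β-aryloxyacrylate.

Step 5
Reactants: 12 4,4'-diethoxy-6,6'-bis(triisopropylsiloxy)biphenyl-2,2'-diol; 14 allyl 3-(4-methoxyphenyl)prop-2-ynoate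
Product: 15 diallyl (2Z,2'Z)-3,3'-{[4,4'-diethoxy-6,6'-bis(triisopropylsiloxy)biphenyl-2,2'-diyl]bis(oxy)}bis[3-(4-methoxyphenyl)prop-2-enoate]
Conditions: 14 (2.6 equiv), K2CO3 (anhydrous), 4 Å MS, DMF, 60 °C
Reagents that add atoms: none
Why: Base-mediated oxa-Michael addition of each phenoxide to the ynoate (the classical β-aryloxycinnamate entry to flavones), with anti addition placing the aryloxy group cis to the ester; only the future O1 is free on each ring, so each ring should be vinylated exactly once, and no stereocentre arises.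

Step 6
Reactants: 15 diallyl (2Z,2'Z)-3,3'-{[4,4'-diethoxy-6,6'-bis(triisopropylsiloxy)biphenyl-2,2'-diyl]bis(oxy)}bis[3-(4-methoxyphenyl)prop-2-enoate]
Product: 16 (2Z,2'Z)-3,3'-{[4,4'-diethoxy-6,6'-bis(triisopropylsiloxy)biphenyl-2,2'-diyl]bis(oxy)}bis[3-(4-methoxyphenyl)prop-2-enoic acid]
Conditions: Pd(PPh3)4 (5 mol %), PhSiH3, CH2Cl2, rt; aq. citric acid
Reagents that add atoms: none
Why: Tsuji–Trost deallylation, in which the zerovalent palladium catalyst ionises the allyl ester and PhSiH3 reduces the π-allyl complex to propene, so the acids are freed without hydroxide, which could cleave the aryl silyl ethers or attack the β-aryloxyacrylate.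

Step 7
Reactants: 16 (2Z,2'Z)-3,3'-{[4,4'-diethoxy-6,6'-bis(triisopropylsiloxy)biphenyl-2,2'-diyl]bis(oxy)}bis[3-(4-methoxyphenyl)prop-2-enoic acid]
Product: 18 5,5''-diethoxy-4',4'''-dimethoxy-7,7''-bis(triisopropylsiloxy)-8,8''-biflavone, via bis(trifluoroacetic) mixed anhydride 17 (not isolated)
Conditions: TFAA (6 equiv), CH2Cl2, 0 °C → rt
Reagents that add atoms: none
Why: Activation as the mixed trifluoroacetic anhydride 17 and intramolecular Friedel–Crafts acylation at C4a, the only free position ortho to O1 and activated by three oxygens, should close each ring C as a 4-pyranone; the acidic medium equilibrates any E enol ether to the reactive Z form, while the silyl ethers, stable to trifluoroacetic acid, keep O7 from adding to the protonated enol ether of the other half.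

Step 8
Reactants: 18 5,5''-diethoxy-4',4'''-dimethoxy-7,7''-bis(triisopropylsiloxy)-8,8''-biflavone
Product: 19 5,5''-diethoxy-7,7''-dihydroxy-4',4'''-dimethoxy-8,8''-biflavone
Conditions: Bu4NF, THF, 0 °C; 1 M HCl
Reagents that add atoms: none
Why: Fluoride-induced cleavage of the aryl silyl ethers (Si–F bond formation), to which the flavone and the alkyl ethers are inert.

Step 9
Reactants: 19 5,5''-diethoxy-7,7''-dihydroxy-4',4'''-dimethoxy-8,8''-biflavone
Product: 20 cupressuflavone
Conditions: BBr3 (excess), CH2Cl2, −78 °C → rt; MeOH, H2O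
Reagents that add atoms: none
Why: Lewis-acid ether cleavage by BBr3 (the 5-ethoxy groups assisted by chelation to the C4 carbonyl) should remove the four remaining alkyl groups at or below room temperature, avoiding the pyranone opening and reclosure (Wessely–Moser rearrangement) that hot protic acid could cause.

Compound list
1 | 1,4-bis(trimethylsilyl)buta-1,3-diyne | C[Si](C)(C)C#CC#C[Si](C)(C)C | starting material
2 | triisopropylsilyl triflate | CC(C)[Si](OS(=O)(=O)C(F)(F)F)(C(C)C)C(C)C | starting material
3 | 1,4-dilithiobuta-1,3-diyne | [Li]C#CC#C[Li] | intermediate (not isolated)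
4 | dilithium buta-1,3-diyne-1,4-diolate (bis-ynolate) | [Li]OC#CC#CO[Li] | intermediate (not isolated)
5 | 1,4-bis(triisopropylsiloxy)buta-1,3-diyne | CC(C)[Si](OC#CC#CO[Si](C(C)C)(C(C)C)C(C)C)(C(C)C)C(C)C | intermediate
6 | ethoxyacetylene | CCOC#C | starting material
7 | acetone | CC(C)=O | starting material
8 | ketene | C=C=O | intermediate (not isolated)
9 | 3-ethoxycyclobut-2-en-1-one | CCOC1=CC(=O)C1 | intermediate
10 | 3-ethoxybuta-1,3-dien-1-one (ethoxyvinylketene) | C=C(OCC)C=C=O | intermediate (not isolated)
11 | 5-ethoxy-3-(triisopropylsiloxy)-2-[(triisopropylsiloxy)ethynyl]phenol | CCOc1cc(O)c(C#CO[Si](C(C)C)(C(C)C)C(C)C)c(O[Si](C(C)C)(C(C)C)C(C)C)c1 | intermediate (not isolated)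
12 | 4,4'-diethoxy-6,6'-bis(triisopropylsiloxy)biphenyl-2,2'-diol (racemic axis) | CCOc1cc(O)c(c(O[Si](C(C)C)(C(C)C)C(C)C)c1)-c1c(O)cc(OCC)cc1O[Si](C(C)C)(C(C)C)C(C)C | intermediate
13 | 3-(4-methoxyphenyl)propiolic acid | COc1ccc(cc1)C#CC(O)=O | starting material
14 | allyl 3-(4-methoxyphenyl)prop-2-ynoate | COc1ccc(cc1)C#CC(=O)OCC=C | intermediate
15 | diallyl (2Z,2'Z)-3,3'-{[4,4'-diethoxy-6,6'-bis(triisopropylsiloxy)biphenyl-2,2'-diyl]bis(oxy)}bis[3-(4-methoxyphenyl)prop-2-enoate] | C=CCOC(=O)/C=C(\Oc1cc(OCC)cc(O[Si](C(C)C)(C(C)C)C(C)C)c1-c1c(O/C(=C\C(=O)OCC=C)c2ccc(OC)cc2)cc(OCC)cc1O[Si](C(C)C)(C(C)C)C(C)C)c1ccc(OC)cc1 | intermediate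
16 | (2Z,2'Z)-3,3'-{[4,4'-diethoxy-6,6'-bis(triisopropylsiloxy)biphenyl-2,2'-diyl]bis(oxy)}bis[3-(4-methoxyphenyl)prop-2-enoic acid] | OC(=O)/C=C(\Oc1cc(OCC)cc(O[Si](C(C)C)(C(C)C)C(C)C)c1-c1c(O/C(=C\C(O)=O)c2ccc(OC)cc2)cc(OCC)cc1O[Si](C(C)C)(C(C)C)C(C)C)c1ccc(OC)cc1 | intermediate
17 | bis(trifluoroacetic) mixed anhydride of 16 | FC(F)(F)C(=O)OC(=O)/C=C(\Oc1cc(OCC)cc(O[Si](C(C)C)(C(C)C)C(C)C)c1-c1c(O/C(=C\C(=O)OC(=O)C(F)(F)F)c2ccc(OC)cc2)cc(OCC)cc1O[Si](C(C)C)(C(C)C)C(C)C)c1ccc(OC)cc1 | intermediate (not isolated)
18 | 5,5''-diethoxy-4',4'''-dimethoxy-7,7''-bis(triisopropylsiloxy)-8,8''-biflavone | CCOc1cc(O[Si](C(C)C)(C(C)C)C(C)C)c(-c2c(O[Si](C(C)C)(C(C)C)C(C)C)cc(OCC)c3c(=O)cc(-c4ccc(OC)cc4)oc23)c2oc(-c3ccc(OC)cc3)cc(=O)c12 | intermediate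
19 | 5,5''-diethoxy-7,7''-dihydroxy-4',4'''-dimethoxy-8,8''-biflavone | CCOc1cc(O)c(-c2c(O)cc(OCC)c3c(=O)cc(-c4ccc(OC)cc4)oc23)c2oc(-c3ccc(OC)cc3)cc(=O)c12 | intermediate
20 | cupressuflavone (5,5'',7,7'',4',4'''-hexahydroxy-8,8''-biflavone, racemic axis) | O=c1cc(-c2ccc(O)cc2)oc2c(-c3c(O)cc(O)c4c(=O)cc(-c5ccc(O)cc5)oc34)c(O)cc(O)c12 | target

Total step count: 9. Longest linear sequence: 7 (steps 1, 3, 5, 6, 7, 8, 9); steps 2 and 4 are side branches.

Steps most likely to fail

Step 3. After the first annulation the new phenol may add across the adjacent ynol ether (closure to a siloxybenzofuran), or the hindered aryl-substituted ynol ether may react too slowly with the vinylketene, which then dimerises; in either case the second ring A is not built. The fallback uses known chemistry and makes the axis by a classical biaryl coupling. It sets out from 14: oxa-Michael addition of 3,5-dimethoxyphenol (K2CO3, DMF) should give allyl (Z)-3-(3,5-dimethoxyphenoxy)-3-(4-methoxyphenyl)prop-2-enoate F1; deallylation (Pd(PPh3)4, PhSiH3) the acid (Z)-3-(3,5-dimethoxyphenoxy)-3-(4-methoxyphenyl)prop-2-enoic acid F2; Friedel–Crafts cyclisation in P2O5/MeSO3H 5,7,4'-trimethoxyflavone F3; iodination at C8 (I2, CF3CO2Ag, CH2Cl2) 8-iodo-5,7,4'-trimethoxyflavone F4; Ullmann homocoupling (Cu powder, DMF, 150 °C) cupressuflavone hexamethyl ether F5; and BBr3 demethylation rejoins the route at 20.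

Step 1. The second oxygenation has to take place on a species that is already an ynolate, and the doubly charged bis-ynolate 4 may decompose or be silylated on carbon before both oxygens are capped. The fallback avoids the dianion by oxygenating one end at a time. It sets out from 1: one equivalent of MeLi·LiBr removes a single silyl group, and oxygenation with LiOOtBu followed by 2 should give 1-(triisopropylsiloxy)-4-(trimethylsilyl)buta-1,3-diyne F6, which is isolated. A second cycle of MeLi·LiBr, LiOOtBu and 2 on this neutral mono-ynol ether returns to the route at 5.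

Step 5. The first enol ether may be captured by the neighbouring phenoxide across the axis (seven-membered cyclic ketal), a silyl group may be lost or transferred under the basic conditions so that one ring is vinylated twice, or the hindered phenoxides may add too slowly to the donor-substituted ynoate. The fallback builds rings C by C-acylation first, which needs no differentiation of the two ortho oxygens. It sets out from 12: Bu4NF in THF should give 4,4'-diethoxybiphenyl-2,2',6,6'-tetraol F7, in which C3 and C5 of each ring are equivalent. Friedel–Crafts C-acetylation (AcOH, BF3·OEt2, 80 °C) should give 1,1'-(4,4'-diethoxy-2,2',6,6'-tetrahydroxybiphenyl-3,3'-diyl)diethanone F8, and Claisen–Schmidt condensation with 4-methoxybenzaldehyde (KOH, EtOH) the bis-chalcone (2E,2'E)-1,1'-(4,4'-diethoxy-2,2',6,6'-tetrahydroxybiphenyl-3,3'-diyl)bis[3-(4-methoxyphenyl)prop-2-en-1-one] F9. Oxidative cyclisation (catalytic I2, DMSO, 120 °C) through the hydroxyls ortho to the acyl groups returns to the route at 19.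

Further compounds
F1 | step 3 | allyl (Z)-3-(3,5-dimethoxyphenoxy)-3-(4-methoxyphenyl)prop-2-enoate | C=CCOC(=O)/C=C(\Oc1cc(OC)cc(OC)c1)c1ccc(OC)cc1
F2 | step 3 | (Z)-3-(3,5-dimethoxyphenoxy)-3-(4-methoxyphenyl)prop-2-enoic acid | OC(=O)/C=C(\Oc1cc(OC)cc(OC)c1)c1ccc(OC)cc1
F3 | step 3 | 5,7,4'-trimethoxyflavone | COc1ccc(cc1)-c1cc(=O)c2c(OC)cc(OC)cc2o1
F4 | step 3 | 8-iodo-5,7,4'-trimethoxyflavone | COc1ccc(cc1)-c1cc(=O)c2c(OC)cc(OC)c(I)c2o1
F5 | step 3 | cupressuflavone hexamethyl ether (5,5'',7,7'',4',4'''-hexamethoxy-8,8''-biflavone) | COc1ccc(cc1)-c1cc(=O)c2c(OC)cc(OC)c(c2o1)-c1c(OC)cc(OC)c2c(=O)cc(oc12)-c1ccc(OC)cc1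
F6 | step 1 | 1-(triisopropylsiloxy)-4-(trimethylsilyl)buta-1,3-diyne | CC(C)[Si](OC#CC#C[Si](C)(C)C)(C(C)C)C(C)C
F7 | step 5 | 4,4'-diethoxybiphenyl-2,2',6,6'-tetraol | CCOc1cc(O)c(c(O)c1)-c1c(O)cc(OCC)cc1O
F8 | step 5 | 1,1'-(4,4'-diethoxy-2,2',6,6'-tetrahydroxybiphenyl-3,3'-diyl)diethanone | CCOc1cc(O)c(c(O)c1C(C)=O)-c1c(O)cc(OCC)c(C(C)=O)c1O
F9 | step 5 | (2E,2'E)-1,1'-(4,4'-diethoxy-2,2',6,6'-tetrahydroxybiphenyl-3,3'-diyl)bis[3-(4-methoxyphenyl)prop-2-en-1-one] | CCOc1cc(O)c(c(O)c1C(=O)/C=C/c1ccc(OC)cc1)-c1c(O)cc(OCC)c(C(=O)/C=C/c2ccc(OC)cc2)c1O
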